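**Strategy.** Target numbering: O1–O2–C3(OH)–C4–C5–C6. The ring is cut across O1–C6 and C3–C4, giving an O–O–C3 unit at the acid oxidation level and the C4–C5–C6 triad. Key step, a formal [3+3] annulation: a silylperoxy orthoacetate opens a formyl-activated enantiopure cyclopropane at its quaternary carbon (C6, inversion), and the resulting enol ether closes onto the orthoester carbon C3. It exploits the 1,3-relationship of peroxy-bearing quaternary C6 and ketone α-carbon C4, and the hemiketal C3 as a masked acyl group. The formyl group on C4 is then excised by retro-Claisen cleavage, setting C4 and C3 thermodynamically. The side-chain centre is bought; the cyclopropane comes from a Charette cyclopropanation.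

Key step: step 10

Assumption (chemistry): opening at the quaternary cyclopropane carbon is taken to occur with inversion, and compounds 13–15 are carried as mixtures at the cyano/formyl-bearing ring carbon, which becomes planar in step 10.

**Step 1**
Reactants: 1 (7-bromoheptyl)benzene; 2 (S)-3-bromo-2-methylpropan-1-ol
Product: 4 (R)-2-methyl-10-phenyldecan-1-ol, via Grignard reagent 3 (not isolated)
Conditions: 1 (2.4 equiv), Mg, THF, 40 °C; then 2, Li2CuCl4 (5 mol%), THF, −20 → 20 °C; aq. NH4Cl
Reagents that add atoms: none
Why: Kochi-type copper-catalysed sp3–sp3 cross-coupling of an alkyl Grignard reagent with a primary bromide (the first equivalent of 3 converts the hydroxyl group into its magnesium alkoxide); the bought stereocentre is not touched.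

**Step 2**
Reactants: 4 (R)-2-methyl-10-phenyldecan-1-ol
Product: 5 (R)-1-iodo-2-methyl-10-phenyldecane
Conditions: I2, PPh3, imidazole, CH2Cl2, 0 → 20 °C
Reagents that add atoms: iodine, [I][I]
Why: Appel-type iodination of a primary alcohol through the alkoxyphosphonium iodide; the substitution occurs at the CH2 group, so the adjacent stereocentre is unchanged.

**Step 3**
Reactants: 5 (R)-1-iodo-2-methyl-10-phenyldecane
Product: 6 (4R)-4-methyl-12-phenyldodec-1-yne
Conditions: LiC≡CH·H2NCH2CH2NH2, DMSO, 15 → 25 °C
Reagents that add atoms: lithium acetylide–ethylenediamine complex, [Li]C#C.NCCN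
Why: SN2 alkylation of lithium acetylide by a primary iodide in a dipolar aprotic solvent, which should outrun elimination at this β-branched centre.

**Step 4**
Reactants: 6 (4R)-4-methyl-12-phenyldodec-1-yne
Product: 8 (2E,5R)-3,5-dimethyl-13-phenyltridec-2-en-1-ol, via alkenylalane 7 (not isolated)
Conditions: Me3Al (2.5 equiv), Cp2ZrCl2 (0.25 equiv), CH2Cl2, 0 → 23 °C; then (CH2O)n, THF, 0 → 23 °C; aq. HCl
Reagents that add atoms: trimethylaluminium, C[Al](C)C; paraformaldehyde (as formaldehyde), C=O
Why: Negishi zirconium-catalysed syn-carboalumination places the methyl group on the internal and aluminium on the terminal alkyne carbon, and the alkenylalane adds to formaldehyde with retention, so the E geometry is set stereospecifically.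

**Step 5**
Reactants: 8 (2E,5R)-3,5-dimethyl-13-phenyltridec-2-en-1-ol
Product: 9 [(1R,2R)-2-methyl-2-[(2R)-2-methyl-10-phenyldecyl]cyclopropyl]methanol
Conditions: Et2Zn, CH2I2, DME, CH2Cl2, −10 °C; (4S,5S)-2-butyl-N,N,N′,N′-tetramethyl-1,3,2-dioxaborolane-4,5-dicarboxamide (1.2 equiv), −10 → 23 °C; aq. NH4Cl
Reagents that add atoms: diiodomethane, ICI
Why: Charette asymmetric Simmons–Smith cyclopropanation, in which the zinc alkoxide bound to the chiral dioxaborolane delivers CH2 to one alkene face (reagent control; the (4S,5S) ligand is chosen as the enantiomer of the one that gives the (1S,2S) cyclopropane from cinnamyl alcohol), and syn addition to the E alkene fixes both ring stereocentres.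

**Step 6**
Reactants: 9 [(1R,2R)-2-methyl-2-[(2R)-2-methyl-10-phenyldecyl]cyclopropyl]methanol
Product: 11 (1R,2R)-2-methyl-2-[(2R)-2-methyl-10-phenyldecyl]cyclopropane-1-carbonitrile, via cyclopropanecarbaldehyde 10 (not isolated)
Conditions: TEMPO (10 mol%), PhI(OAc)2 (2.2 equiv), NH4OAc (4 equiv), MeCN/H2O 9:1, 23 °C
Reagents that add atoms: ammonium acetate, [NH4+].CC(=O)[O-]
Why: one-pot oxidative conversion of a primary alcohol into a nitrile (oxoammonium oxidation to the aldehyde, condensation with ammonia, second oxidation of the aldimine); the quaternary ring carbon is not affected.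

**Step 7**
Reactants: 11 (1R,2R)-2-methyl-2-[(2R)-2-methyl-10-phenyldecyl]cyclopropane-1-carbonitrile
Product: 13 (2R)-1,2-dimethyl-2-[(2R)-2-methyl-10-phenyldecyl]cyclopropane-1-carbonitrile (both C1 epimers), via lithiated nitrile 12 (not isolated)
Conditions: LiN(iPr)2, THF, −78 °C; MeI, −78 → 0 °C
Reagents that add atoms: iodomethane, CI
Why: α-deprotonation of a cyclopropanecarbonitrile to its N-lithio keteniminate and C-methylation; the new quaternary C1 is formed without control, which is harmless because it becomes planar in step 10.

**Step 8**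
Reactants: 13 (2R)-1,2-dimethyl-2-[(2R)-2-methyl-10-phenyldecyl]cyclopropane-1-carbonitrile
Product: 15 (2R)-1,2-dimethyl-2-[(2R)-2-methyl-10-phenyldecyl]cyclopropane-1-carbaldehyde (both C1 epimers), via aluminium imine 14 (not isolated)
Conditions: iBu2AlH, CH2Cl2, −78 °C; then aq. KNaC4H4O6, 23 °C
Reagents that add atoms: water, O
Why: half-reduction of the nitrile by iBu2AlH stops at the N-aluminio imine, which is hydrolysed to the aldehyde on work-up; the aldehyde has no α-hydrogen and cannot epimerise or enolise.

**Step 9**
Reactants: 16 1,1-dimethoxyethene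
Product: 18 triethyl[(1,1-dimethoxyethyl)peroxy]silane, via hydroperoxide 17 (not isolated)
Conditions: H2O2·urea (3 equiv), pyridinium p-toluenesulfonate (2 mol%), Et2O, 0 °C; filter; then Et3SiCl, imidazole, CH2Cl2, 0 °C
Reagents that add atoms: hydrogen peroxide–urea, OO.NC(N)=O; chlorotriethylsilane, CC[Si](Cl)(CC)CC
Why: acid-catalysed Markovnikov addition of a hydroperoxide O–H across an oxygen-substituted alkene (as in orthoester formation from ketene acetals and peroxyketal formation from enol ethers), followed by O-silylation of the hydroperoxide.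

**Step 10**
Reactants: 15 (2R)-1,2-dimethyl-2-[(2R)-2-methyl-10-phenyldecyl]cyclopropane-1-carbaldehyde; 18 triethyl[(1,1-dimethoxyethyl)peroxy]silane
Product: 20 (6S)-3-methoxy-3,4,6-trimethyl-6-[(2R)-2-methyl-10-phenyldecyl]-1,2-dioxane-4-carbaldehyde (C3/C4 diastereomers), via silyl enol ether 19 (not isolated)
Conditions: 18 (1.5 equiv), Et3SiOTf (0.3 equiv), 2,6-di-tert-butyl-4-methylpyridine (0.3 equiv), 4 Å molecular sieves, CH2Cl2, −78 → −30 °C; Et3N quench
Reagents that add atoms: none
Why: Proposed new method: Et3SiOTf silylates the formyl oxygen of 15, giving a cyclopropylcarbinyl-type oxocarbenium ion whose C1–C2 bond (C4–C6 of the target) can release a tertiary cation, and the silylated peroxy oxygen of 18 attacks that quaternary carbon from the rear, passing its silyl group to triflate and leaving silyl enol ether 19 (O1–C6 formed). The regenerated silyl triflate then ionises one methoxy group of the tethered peroxy ortho ester to a peroxy-stabilised alkoxycarbenium ion, which the enol ether captures in a 6-(enolexo)-exo-trig Mukaiyama-type closure of the 1,2-dioxane (C3–C4 formed), with Et3SiOMe as the only by-product. The closest known reaction types are the iodotrimethylsilane homo-conjugate opening of cyclopropyl carbonyl compounds to γ-substituted silyl enol ethers, stereoinvertive nucleophilic substitution at quaternary cyclopropylcarbinyl carbons, Lewis-acid opening of oxetanes by hydroperoxides with inversion at a tertiary carbon, formal [3+3] annulations of donor–acceptor cyclopropanes with nitrones, and Mukaiyama alkylations with ortho esters; none has been shown with a peroxide nucleophile on a cyclopropane. C6 is set by backside attack on the (2R) ring carbon of 15 (inversion, giving 6S), while C3 and C4 are formed without control and are both reset in step 11. The step needs attack at the quaternary ring carbon and not at the ring CH2, and by the peroxy oxygen and not by a methoxy oxygen or the carbonyl oxygen (Cloke–Wilson ring expansion); the cationic character at the dialkylated carbon, the α-effect of the peroxide, O-silylation of the carbonyl group, the absence of an α-hydrogen in 15 and the low temperature are relied on for this.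

**Step 11**
Reactants: 20 (6S)-3-methoxy-3,4,6-trimethyl-6-[(2R)-2-methyl-10-phenyldecyl]-1,2-dioxane-4-carbaldehyde
Product: 22 (3S,4R,6S)-3,4,6-trimethyl-6-[(2R)-2-methyl-10-phenyldecyl]-1,2-dioxan-3-ol (target), via hemiketal aldehyde 21 (not isolated)
Conditions: 0.5 M HCl, THF/H2O, 0 → 23 °C; then K2CO3 (0.5 equiv), MeOH, 0 → 23 °C; pH 7 buffer
Reagents that add atoms: water, O
Why: aqueous acid hydrolyses the methyl peroxyketal to hemiketal 21, whose open-chain tautomer is a non-enolisable α-formyl ketone that loses methyl formate by retro-Claisen cleavage with methoxide; C4 is then protonated and equilibrated through the open-chain γ-hydroperoxy ketone toward the isomer with equatorial 4-methyl and equatorial 6-alkyl chain (the 4-epimer must place the branched chain axial or suffer a 1,3-diaxial methyl/methyl contact), and C3 settles by ring–chain tautomerism with axial OH (anomeric effect).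

**Compound list**

1 | (7-bromoheptyl)benzene | BrCCCCCCCc1ccccc1 | starting material
2 | (S)-3-bromo-2-methylpropan-1-ol | OC[C@H](C)CBr | starting material
3 | (7-phenylheptyl)magnesium bromide | Br[Mg]CCCCCCCc1ccccc1 | intermediate (not isolated)
4 | (R)-2-methyl-10-phenyldecan-1-ol | OC[C@H](C)CCCCCCCCc1ccccc1 | intermediate
5 | (R)-1-iodo-2-methyl-10-phenyldecane | IC[C@H](C)CCCCCCCCc1ccccc1 | intermediate
6 | (4R)-4-methyl-12-phenyldodec-1-yne | C#CC[C@H](C)CCCCCCCCc1ccccc1 | intermediate
7 | dimethyl[(1E,4R)-2,4-dimethyl-12-phenyldodec-1-en-1-yl]alumane | C[Al](C)/C=C(\C)C[C@H](C)CCCCCCCCc1ccccc1 | intermediate (not isolated)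
8 | (2E,5R)-3,5-dimethyl-13-phenyltridec-2-en-1-ol | OC/C=C(C)/C[C@H](C)CCCCCCCCc1ccccc1 | intermediate
9 | [(1R,2R)-2-methyl-2-[(2R)-2-methyl-10-phenyldecyl]cyclopropyl]methanol | OC[C@@H]1C[C@@]1(C)C[C@H](C)CCCCCCCCc1ccccc1 | intermediate
10 | (1R,2R)-2-methyl-2-[(2R)-2-methyl-10-phenyldecyl]cyclopropane-1-carbaldehyde | O=C[C@@H]1C[C@@]1(C)C[C@H](C)CCCCCCCCc1ccccc1 | intermediate (not isolated)
11 | (1R,2R)-2-methyl-2-[(2R)-2-methyl-10-phenyldecyl]cyclopropane-1-carbonitrile | N#C[C@@H]1C[C@@]1(C)C[C@H](C)CCCCCCCCc1ccccc1 | intermediate
12 | N-lithio keteniminate of 11, lithium {[(2R)-2-methyl-2-[(2R)-2-methyl-10-phenyldecyl]cyclopropylidene]methylidene}azanide | [Li]N=C=C1C[C@@]1(C)C[C@H](C)CCCCCCCCc1ccccc1 | intermediate (not isolated)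
13 | (2R)-1,2-dimethyl-2-[(2R)-2-methyl-10-phenyldecyl]cyclopropane-1-carbonitrile (both C1 epimers) | N#CC1(C)C[C@@]1(C)C[C@H](C)CCCCCCCCc1ccccc1 | intermediate
14 | N-[bis(2-methylpropyl)alumanyl]-1-[(2R)-1,2-dimethyl-2-[(2R)-2-methyl-10-phenyldecyl]cyclopropyl]methanimine | CC(C)C[Al](CC(C)C)N=CC1(C)C[C@@]1(C)C[C@H](C)CCCCCCCCc1ccccc1 | intermediate (not isolated)
15 | (2R)-1,2-dimethyl-2-[(2R)-2-methyl-10-phenyldecyl]cyclopropane-1-carbaldehyde (both C1 epimers) | O=CC1(C)C[C@@]1(C)C[C@H](C)CCCCCCCCc1ccccc1 | intermediate
16 | 1,1-dimethoxyethene | C=C(OC)OC | starting material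
17 | 1-hydroperoxy-1,1-dimethoxyethane | CC(OC)(OC)OO | intermediate (not isolated)
18 | triethyl[(1,1-dimethoxyethyl)peroxy]silane | CC(OC)(OC)OO[Si](CC)(CC)CC | intermediate
19 | triethyl{[(4S,6R)-4-[(1,1-dimethoxyethyl)peroxy]-2,4,6-trimethyl-14-phenyltetradec-1-en-1-yl]oxy}silane (E/Z mixture) | CC(OC)(OC)OO[C@](C)(CC(C)=CO[Si](CC)(CC)CC)C[C@H](C)CCCCCCCCc1ccccc1 | intermediate (not isolated)
20 | (6S)-3-methoxy-3,4,6-trimethyl-6-[(2R)-2-methyl-10-phenyldecyl]-1,2-dioxane-4-carbaldehyde (C3/C4 diastereomers) | COC1(C)OO[C@](C)(CC1(C)C=O)C[C@H](C)CCCCCCCCc1ccccc1 | intermediate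
21 | (6S)-3-hydroxy-3,4,6-trimethyl-6-[(2R)-2-methyl-10-phenyldecyl]-1,2-dioxane-4-carbaldehyde (C3/C4 diastereomers) | OC1(C)OO[C@](C)(CC1(C)C=O)C[C@H](C)CCCCCCCCc1ccccc1 | intermediate (not isolated)
22 | (3S,4R,6S)-3,4,6-trimethyl-6-[(2R)-2-methyl-10-phenyldecyl]-1,2-dioxan-3-ol | C[C@H](CCCCCCCCc1ccccc1)C[C@@]1(C)C[C@@H](C)[C@@](C)(O)OO1 | target

**Step count.** Total: 11 steps. Longest linear sequence: 10 steps (steps 1–8, 10, 11); step 9 is a one-step side branch.

**Steps most likely to fail**

1. Step 10 (proposed new method). The silyl peroxide may be too weak a nucleophile for the activated cyclopropane. Methoxy transfer from the ortho ester, ring expansion of the silylated formylcyclopropane to a dihydrofuran, or ionisation to a free tertiary cation with loss of configuration at C6 could then take over. The fallback uses known chemistry, sets out from iodide 5 and returns at 22. Li2CuCl4-catalysed coupling of 5 with isopropenylmagnesium bromide should give (4R)-2,4-dimethyl-12-phenyldodec-1-ene F1. Aerobic oxidation of 3-methylpentane-2,4-dione with catalytic Mn(OAc)3 (trivalent manganese) in AcOH under O2 in the presence of F1 should give 1-[3-hydroxy-3,4,6-trimethyl-6-[(2R)-2-methyl-10-phenyldecyl]-1,2-dioxan-4-yl]ethan-1-one F2. This proceeds by radical addition to the alkene terminus, capture of O2 by the tertiary radical and hemiketalisation. Retro-Claisen deacetylation (K2CO3, MeOH) then delivers 22. This alternative builds the ring through a different set of bonds and gives up control of C6, so the C6 epimer would have to be removed by chromatography.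

2. Step 11. The thermodynamic bias at C4 may be insufficient, because the methyl and the branched alkyl group on C6 differ little in size, so equilibration could stop at a mixture. The open-chain hydroperoxy ketone may also degrade slowly under base. The fallback sets out from 20 and returns at 22. Instead of relying on a single equilibration, the C4 epimer formed beside 22, (3R,4S,6S)-3,4,6-trimethyl-6-[(2R)-2-methyl-10-phenyldecyl]-1,2-dioxan-3-ol F3, is separated by chromatography and recycled. Brief exposure of F3 to a catalytic amine base (DBU, CH2Cl2) re-opens it to the hydroperoxy ketone, epimerises C4 and feeds material back to 22. Repeating the separation and recycling loop should converge the material on 22.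

3. Step 9. Adventitious water may hydrolyse the ketene acetal, double addition may give the symmetrical peroxide, and the free hydroperoxide 17 may decompose before silylation. The fallback sets out from 16 and returns at 18 with the order of bond formation reversed. Et3SiCl is first converted into triethylsilyl hydroperoxide F4 (H2O2·urea, imidazole, Et2O). F4 is then added across 16 under pyridinium p-toluenesulfonate catalysis, which should give 18 without passing through 17.

**Further compounds**

F1 | step 10 | (4R)-2,4-dimethyl-12-phenyldodec-1-ene | C=C(C)C[C@H](C)CCCCCCCCc1ccccc1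
F2 | step 10 | 1-[3-hydroxy-3,4,6-trimethyl-6-[(2R)-2-methyl-10-phenyldecyl]-1,2-dioxan-4-yl]ethan-1-one | CC(=O)C1(C)CC(C)(C[C@H](C)CCCCCCCCc2ccccc2)OOC1(C)O
F3 | step 11 | (3R,4S,6S)-3,4,6-trimethyl-6-[(2R)-2-methyl-10-phenyldecyl]-1,2-dioxan-3-ol | C[C@H](CCCCCCCCc1ccccc1)C[C@@]1(C)C[C@H](C)[C@](C)(O)OO1
F4 | step 9 | triethylsilyl hydroperoxide | CC[Si](CC)(CC)OO
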